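The benzene ring of the dihydroisocoumarin is built, not bought. Its C5–C6–C7–C8 edge, with oxygen on C6 and C8, is the diene unit of 1,3-dimethoxycyclohexa-1,3-diene, and C8a–C4a is the triple bond of an open-chain 5-hydroxyalk-2-ynoate that already carries C1 (ester), C4 and the C3 carbinol stereocentre with the full side chain. One thermal operation, a Diels–Alder addition followed by loss of ethylene (Alder–Rickert), forms C8–C8a and C4a–C5 and delivers the tetrasubstituted resorcylate with every substituent in place. The stereocentre comes from (R)-epichlorohydrin. Lactonisation and a BCl3 unmasking of the peri phenol and the terminal alcohol finish the synthesis.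

Key step: step 7

Remark: locants C1 to C8a are those of the 3,4-dihydroisocoumarin (isochroman-1-one) skeleton of the target; diene 12 is used as the distilled isomer mixture enriched in the conjugated form.

Step 1
Reactants: 1 10-bromodecan-1-ol
Product: 2 benzyl 10-bromodecyl ether
Conditions: BnOC(=NH)CCl3 (1.3 equiv), TfOH (5 mol %), CH2Cl2–cyclohexane, 0 °C → rt
Reagents that add atoms: benzyl 2,2,2-trichloroacetimidate, N=C(OCc1ccccc1)C(Cl)(Cl)Cl
Why: Acid-catalysed benzyl transfer from the trichloroacetimidate (Bundle–Iversen O-benzylation) etherifies the alcohol without generating an alkoxide, so the primary bromide is not displaced.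

Step 2
Reactants: 2 benzyl 10-bromodecyl ether; 3 (R)-epichlorohydrin
Product: 5 (R)-13-benzyloxy-1-chlorotridecan-2-ol, via 10-benzyloxydecylmagnesium bromide 4 (not isolated)
Conditions: Mg, THF, 45 °C (I2 crystal); then CuI (10 mol %), 3 (0.85 equiv), THF, −40 → −20 °C; aq NH4Cl
Reagents that add atoms: none
Why: Grignard formation followed by CuI-catalysed SN2 opening of the epoxide at its unsubstituted CH2, which at low temperature is much faster than attack at C–Cl; the C–O bond of the stereocentre is untouched, so the (R) centre of 3 is carried into 5.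

Step 3
Reactants: 5 (R)-13-benzyloxy-1-chlorotridecan-2-ol
Product: 6 (R)-2-(11-benzyloxyundecyl)oxirane
Conditions: K2CO3, MeOH, rt
Reagents that add atoms: none
Why: Intramolecular Williamson etherification: the alkoxide displaces the neighbouring primary chloride, the oxygen stays on the stereocentre and the (R) configuration is retained.

Step 4
Reactants: 6 (R)-2-(11-benzyloxyundecyl)oxirane; 7 ethyl propiolate
Product: 9 ethyl (R)-16-benzyloxy-5-hydroxyhexadec-2-ynoate, via ethyl 3-lithiopropiolate 8 (not isolated)
Conditions: 7 (2 equiv), n-BuLi (2 equiv), THF, −78 °C; BF3·OEt2 (2 equiv); then 6, −78 °C; then H2O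
Reagents that add atoms: none
Why: Yamaguchi–Hirao alkynylation: the BF3-activated terminal epoxide is opened at its CH2 by the lithium acetylide at −78 °C, where lithiated propiolate is stable and the benzyl ether is inert; the carbinol C–O bond is not broken, so the centre stays (R).

Step 5
Reactants: 10 1,3-dimethoxybenzene
Product: 11 1,5-dimethoxycyclohexa-1,4-diene
Conditions: Na, liq. NH3, EtOH, THF, −78 → −33 °C; then H2O
Reagents that add atoms: none
Why: Birch reduction: protonation of the radical anion and of the cyclohexadienyl anion leaves both methoxy groups on the remaining double bonds, giving the 2,5-dihydro (skipped) diene.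

Step 6
Reactants: 11 1,5-dimethoxycyclohexa-1,4-diene
Product: 12 1,3-dimethoxycyclohexa-1,3-diene
Conditions: t-BuOK (0.2 equiv), DMSO, rt; distil from K2CO3
Reagents that add atoms: none
Why: Base-mediated prototropic conjugation of a skipped diene through the pentadienyl anion formed at the CH2 between the two enol ether carbons; the conjugated bis-enol ether is the more stable isomer, and any remaining 11 is inert in step 7.

Step 7
Reactants: 9 ethyl (R)-16-benzyloxy-5-hydroxyhexadec-2-ynoate; 12 1,3-dimethoxycyclohexa-1,3-diene
Product: 14 ethyl 2-[(R)-13-benzyloxy-2-hydroxytridecyl]-4,6-dimethoxybenzoate, via bicyclo[2.2.2]octadiene cycloadduct 13 (not isolated)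
Conditions: 12 (4 equiv), neat, BHT (cat.), base-washed sealed tube, 185 °C
Reagents that add atoms: none
Why: The bis-enol ether diene 12 (raised HOMO) adds thermally to the ester-activated triple bond of 9 in a normal-demand [4+2] cycloaddition, and the bicyclo[2.2.2]octa-2,5-diene 13 then expels its CH2–CH2 bridge as ethylene in a retro-[4+2] step driven by aromatisation; this is the Alder–Rickert reaction, the established way to 6-alkyl-2,4-dimethoxybenzoates from alk-2-ynoates. The only ring closed is the six-membered carbocycle, formed by intermolecular cycloaddition that makes C8–C8a and C4a–C5 in one concerted, asynchronous event; the lactone stays open here. The step needs regiocontrol: the unsubstituted diene terminus, which carries the largest HOMO coefficient because both methoxy groups push electron density onto it, bonds to the beta carbon of the ynoate, and the methoxy-bearing terminus bonds to the alpha carbon, so one OMe ends up ortho (C8) and the other para (C6) to the ester. No lasting stereocentre is created: the bridgehead centres of 13 arise as two diastereomers that both collapse to the same arene, and the C3 carbinol, whose bonds are not involved, keeps its (R) configuration. The neutral, acid-free melt protects the enol ethers and the free hydroxyl, and any 14 that already lactonises in the hot mixture simply anticipates step 8.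

Step 8
Reactants: 14 ethyl 2-[(R)-13-benzyloxy-2-hydroxytridecyl]-4,6-dimethoxybenzoate
Product: 15 (R)-3-(11-benzyloxyundecyl)-6,8-dimethoxy-3,4-dihydroisocoumarin
Conditions: p-TsOH·H2O (5 mol %), toluene, 80 °C
Reagents that add atoms: none
Why: Acid-catalysed intramolecular transesterification (6-exo-trig acyl substitution) of the secondary hydroxyl on the neighbouring ester closes the delta-lactone with loss of ethanol; the C3–O bond is not broken, so C3 stays (R).

Step 9
Reactants: 15 (R)-3-(11-benzyloxyundecyl)-6,8-dimethoxy-3,4-dihydroisocoumarin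
Product: 17 (R)-8-hydroxy-3-(11-hydroxyundecyl)-6-methoxy-3,4-dihydroisocoumarin, via O-dichloroboryl dimethoxy lactone 16 (not isolated)
Conditions: BCl3 (5 equiv), C6HMe5 (3 equiv), CH2Cl2, −78 → 0 °C; then H2O
Reagents that add atoms: none
Why: BCl3 cleaves the primary benzyl ether at low temperature, pentamethylbenzene trapping the benzyl cation by Friedel–Crafts alkylation, and on warming boron chelated between the lactone carbonyl and the peri 8-methoxy oxygen delivers chloride to that methyl only, leaving the 6-OMe and the lactone intact; aqueous work-up frees both hydroxyls.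

Compound list
1 | 10-bromodecan-1-ol | OCCCCCCCCCCBr | starting material
2 | benzyl 10-bromodecyl ether | BrCCCCCCCCCCOCc1ccccc1 | intermediate
3 | (R)-epichlorohydrin | ClC[C@H]1CO1 | starting material
4 | 10-benzyloxydecylmagnesium bromide | Br[Mg]CCCCCCCCCCOCc1ccccc1 | intermediate
5 | (R)-13-benzyloxy-1-chlorotridecan-2-ol | ClC[C@H](O)CCCCCCCCCCCOCc1ccccc1 | intermediate
6 | (R)-2-(11-benzyloxyundecyl)oxirane | c1ccccc1COCCCCCCCCCCC[C@@H]1CO1 | intermediate
7 | ethyl propiolate | CCOC(=O)C#C | starting material
8 | ethyl 3-lithiopropiolate | CCOC(=O)C#C[Li] | intermediate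
9 | ethyl (R)-16-benzyloxy-5-hydroxyhexadec-2-ynoate | CCOC(=O)C#CC[C@H](O)CCCCCCCCCCCOCc1ccccc1 | intermediate
10 | 1,3-dimethoxybenzene | COc1cccc(OC)c1 | starting material
11 | 1,5-dimethoxycyclohexa-1,4-diene | COC1=CCC=C(OC)C1 | intermediate
12 | 1,3-dimethoxycyclohexa-1,3-diene | COC1=CC(OC)=CCC1 | intermediate
13 | ethyl 3-[(R)-13-benzyloxy-2-hydroxytridecyl]-1,5-dimethoxybicyclo[2.2.2]octa-2,5-diene-2-carboxylate (both bridgehead diastereomers, bridgehead descriptors left open) | CCOC(=O)C1=C(C[C@H](O)CCCCCCCCCCCOCc3ccccc3)C2CCC1(OC)C=C2OC | intermediate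
14 | ethyl 2-[(R)-13-benzyloxy-2-hydroxytridecyl]-4,6-dimethoxybenzoate | CCOC(=O)c1c(OC)cc(OC)cc1C[C@H](O)CCCCCCCCCCCOCc1ccccc1 | intermediate
15 | (R)-3-(11-benzyloxyundecyl)-6,8-dimethoxy-3,4-dihydroisocoumarin | COc1cc(OC)c2c(c1)C[C@@H](CCCCCCCCCCCOCc1ccccc1)OC2=O | intermediate
16 | (R)-3-[11-(dichloroboryloxy)undecyl]-6,8-dimethoxy-3,4-dihydroisocoumarin | COc1cc(OC)c2c(c1)C[C@@H](CCCCCCCCCCCOB(Cl)Cl)OC2=O | intermediate
17 | (R)-8-hydroxy-3-(11-hydroxyundecyl)-6-methoxy-3,4-dihydroisocoumarin | COc1cc(O)c2c(c1)C[C@@H](CCCCCCCCCCCO)OC2=O | target

Total step count: 9 steps.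
Longest linear sequence: 7 steps (1 → 2 → 3 → 4 → 7 → 8 → 9, from 10-bromodecan-1-ol); the diene arm (steps 5 and 6) joins at step 7.

Steps most likely to fail

Step 7. The cycloaddition to the beta-alkylated ynoate may be slower than thermal degradation of the diene and the ynoate, or regiocontrol may erode at the temperature needed for ethylene loss. The fallback builds the same lactone on a ready-made arene; it sets out from epoxide 6 and comes back at lactone 15. Epoxide 6 would be opened at its CH2 terminus by (3,5-dimethoxyphenyl)magnesium chloride with CuI catalysis (THF, −30 °C) to give (R)-13-benzyloxy-1-(3,5-dimethoxyphenyl)tridecan-2-ol F1. NBS in MeCN at 0 °C should brominate the ring para to one methoxy group and ortho to the side chain, giving (R)-13-benzyloxy-1-(2-bromo-3,5-dimethoxyphenyl)tridecan-2-ol F2. A carbonylative lactonisation (PdCl2(PPh3)2 cat., CO, K2CO3, DMF, 100 °C) would then insert C1 between the ring and the hydroxyl and close the lactone to 15.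

Step 9. Benzyl ether cleavage may stay incomplete at the low temperature that keeps the 6-methoxy group safe, benzyl cation may be transferred to the electron-rich ring, or demethylation may run on to C6 on warming. The fallback separates the two deprotections; it sets out from 15 and comes back at target 17. Hydrogenolysis (H2, Pd/C, EtOAc, rt) would remove the benzyl group without any cationic intermediate and give (R)-3-(11-hydroxyundecyl)-6,8-dimethoxy-3,4-dihydroisocoumarin F3. BCl3 alone (CH2Cl2, −78 → 0 °C), which then has only the chelated 8-O-methyl ether to cleave, would give 17.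

Step 4. The lithiated propiolate may decompose before it opens the epoxide, or the BF3-activated epoxide may rearrange instead of being alkynylated. The fallback introduces the ester after the epoxide opening; it sets out from 6 and comes back at ynoate 9. Lithium acetylide–ethylenediamine complex in DMSO at rt would open 6 at its CH2 to give (R)-15-benzyloxypentadec-1-yn-4-ol F4. Silylation (TBSCl, imidazole, DMF) would give (R)-15-benzyloxy-4-(tert-butyldimethylsilyloxy)pentadec-1-yne F5. Deprotonation with n-BuLi (THF, −78 °C) and quenching with ClCO2Et would give ethyl (R)-16-benzyloxy-5-(tert-butyldimethylsilyloxy)hexadec-2-ynoate F6. HF·pyridine in THF at 0 °C would then remove the silyl group to give 9.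

Further compounds
F1 | step 7 | (R)-13-benzyloxy-1-(3,5-dimethoxyphenyl)tridecan-2-ol | COc1cc(OC)cc(C[C@H](O)CCCCCCCCCCCOCc2ccccc2)c1
F2 | step 7 | (R)-13-benzyloxy-1-(2-bromo-3,5-dimethoxyphenyl)tridecan-2-ol | COc1cc(OC)c(Br)c(C[C@H](O)CCCCCCCCCCCOCc2ccccc2)c1
F3 | step 9 | (R)-3-(11-hydroxyundecyl)-6,8-dimethoxy-3,4-dihydroisocoumarin | COc1cc(OC)c2c(c1)C[C@@H](CCCCCCCCCCCO)OC2=O
F4 | step 4 | (R)-15-benzyloxypentadec-1-yn-4-ol | C#CC[C@H](O)CCCCCCCCCCCOCc1ccccc1
F5 | step 4 | (R)-15-benzyloxy-4-(tert-butyldimethylsilyloxy)pentadec-1-yne | C#CC[C@H](O[Si](C)(C)C(C)(C)C)CCCCCCCCCCCOCc1ccccc1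
F6 | step 4 | ethyl (R)-16-benzyloxy-5-(tert-butyldimethylsilyloxy)hexadec-2-ynoate | CCOC(=O)C#CC[C@H](O[Si](C)(C)C(C)(C)C)CCCCCCCCCCCOCc1ccccc1
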